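A small charge, c(D) = 2.0 mM with D as the limiting reagent and E waiting in the second phase, gives a J curve that rises and then falls in Wednesday's run and one that rises and flattens within the scatter in Monday's, so what I read from the earlier runs is when J peaks.

| flask | D | E | temperature | remark | time | volume of the second phase over the first |
|---|---|---|---|---|---|---|
| Wednesday's | 2 mM | 5.2 equiv | 88 °C | run made earlier |  |  |
| Monday's | 2 mM | 7.3 equiv | 126 °C | run made earlier |  |  |
| south-east | 2.0 mM | 6.00 equiv | 70 °C |  | 3.0 min | 2.0 |
| south-west | 2.0 mM | 6.00 equiv | 110 °C |  | 3.0 min | 2.0 |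
| east | 2.0 mM | 4.00 equiv | 110 °C |  | 3.0 min | 2.0 |
| north-west | 2.0 mM | 6.00 equiv | 140 °C |  | 3.0 min | 2.0 |
| south | 2.0 mM | 4.00 equiv | 140 °C |  | 3.0 min | 2.0 |
| north-east | 2.0 mM | 4.00 equiv | 70 °C |  | 3.0 min | 2.0 |

Wednesday's run (percent of the D charged)

| time / min | J / % |
|---|---|
| 1.00 | 26 |
| 2.00 | 42 |
| 2.50 | 41 |
| 4.00 | 36 |
| 6.00 | 26 |

Monday's run (percent of the D charged)

| time / s | J / % |
|---|---|
| 10.0 | 5 |
| 12.0 | 7 |
| 20.0 | 15 |
| 25.0 | 21 |
| 40.0 | 21 |
| 50.0 | 23 |

(each reading ± 2 percentage points)

- in the second phase: E; everything else is in the first
- charges count per volume of the first phase; a concentration in a rate is the amount of a species over the volume of its own phase; every rate counts per litre of the first phase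
- the earlier runs were read with a standard deviation of 2 percentage points
- the earlier runs hold the two phases in the same ratio of volumes as the flask asked about

1. all flasks from highest to lowest amount of J, in percent of the D charged, at 3.0 min (south-east / south-west / east / north-west / south / north-east)
2. the amount of J, in percent of the D charged of the flask you put first, at 3.0 min
3. the amount of J, in percent of the D charged of the flask you put last, at 3.0 min

Wednesday's J reads highest at 2.00 min at 88 °C, while Monday's, at 126 °C, stays within the scatter of 2 percentage points from 25.0 s to 50.0 s, so I take 40.0 s from that plateau as a reading of its peak time. I call the heat factor the number of times the peak time shortens from Wednesday's temperature to Monday's, 3.00, though it carries Monday's larger E, 7.3 equiv against 5.2 equiv, along with the heat. Spreading that factor evenly on a logarithmic scale over temperature, I reckon a peak time of 3.37 min at 70 °C, which is longer than the asked 3.0 min, and of 1.06 min at 110 °C, which is shorter. So I put the coolest flasks first and the hottest last, with 6.00 equiv of E ahead of 4.00 equiv while J is climbing and behind it once J is past its peak. The margin is thin, for with Monday's last reading taken as its peak, the time at 70 °C shrinks to 3.03 min.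

The forecast gives south-east > north-east > east > south-west > south > north-west, with 52% first and 3% last, on the ground that “Heat therefore destroys selectivity”.

The flasks give south-east > north-east > east > south-west > south > north-west, from 47.5% down to 3.25%.

    G + J → X (k = 4.27 M⁻¹ s⁻¹, Ea = 66.0 kJ mol⁻¹)
    D + G ⇌ J (K = 199 M⁻¹, k = 12.8 M⁻¹ s⁻¹, Ea = 59.0 kJ mol⁻¹, ΔH = −30.0 kJ mol⁻¹)
    G ⇌ E, rate k3*([G] - [E]/K3) per volume of the first phase (partition coefficient = 0.479, kL = 0.00812 s⁻¹)
    (constants at 110 °C)

In south-east, J goes from 27.0% at 1.50 min to 47.5% at 3.00 min, with X at 7.77%, and the asked time is 0.890 of my reckoned peak time. The same flask at 95 °C has a reckoned peak time of 1.63 min, shorter than the asked time, and it ends with more X than J, X 37.0% against J 32.6%.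

(The readings were computed with made-up constants; the scatter is artificial.)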